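**Plan**

1. Retrosynthetic cuts, in order: the C8–O acyl bond; the C3–isopropyl bond (conjugate addition to a C1 enone); the C6–CH3 bond together with a 1,3-shift of oxygen from C6 to C8; the C3a–O bond (epoxide on C3a=C4); then C8a–C3a and C8a–C8 in one operation; last C1–C8a (acid chloride plus diazoethane).
2. Enabling feature (azulene numbering): C8a carries a methyl group and is bonded to the C1 carbonyl and to both C8 and C3a of the seven-membered ring, and C6 sits 1,4 to C3a in that ring. This is the imprint of an α-keto carbene added across the ipso–ortho bond of a para-substituted benzene whose six carbons become C3a–C8.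
3. Forward order: the chain is assembled in steps 1–2, both rings arise together in step 3 (cyclopentanone by the C8a–C3a bond, seven-membered ring by expansion of the arene), and all later steps only adjust functional groups.
4. Stereochemistry: C8a comes from the chiral copper bis(oxazoline) catalyst and is relayed to C1 (hydride anti to the methyl), to C3a (epoxidation directed by the C1 hydroxyl), to C8 (anti reduction directed by the 3a-hydroxyl) and to C3 (isopropyl delivered on the alkoxide-bearing convex face).

Key step: step 3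

Convention: azulene numbering throughout; α is the face of the C8a methyl group, and C8a keeps the absolute configuration fixed in 7 in every later compound.
Assumption: the enantiomer of the phenyl bis(oxazoline) ligand that gives the 8aR azulenone is fixed in a first screen, and the route is written for it.

**Route**

Step 1
Reactants: 1 3-(4-methoxyphenyl)propanoic acid
Product: 2 3-(4-methoxyphenyl)propanoyl chloride
Conditions: (COCl)2 (1.5 equiv), DMF (cat.), CH2Cl2, 0 °C → rt; evaporate
Reagents that add atoms: oxalyl chloride, ClC(=O)C(Cl)=O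
Why: Acid chloride formation through the chloroiminium species from catalytic DMF is neutral and leaves the anisole ring untouched.

Step 2
Reactants: 2 3-(4-methoxyphenyl)propanoyl chloride; 3 N-ethyl-N-nitrosourea
Product: 5 2-diazo-5-(4-methoxyphenyl)pentan-3-one, via diazoethane 4 (not isolated)
Conditions: 3 (3.5 equiv), 40% aq KOH, Et2O, −10 °C; dried ethereal layer, then 2 in Et2O, −20 °C → rt
Reagents that add atoms: none
Why: Acylation of a diazoalkane by an acid chloride (Arndt–Eistert-type diazoketone synthesis) should give 5, a second equivalent of diazoethane removing HCl as chloroethane, so that the diazo carbon carries the methyl group that becomes the angular C8a methyl.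

Step 3
Reactants: 5 2-diazo-5-(4-methoxyphenyl)pentan-3-one
Product: 7 (8aR)-6-methoxy-8a-methyl-3,8a-dihydroazulen-1(2H)-one, via norcaradiene 6 (not isolated)
Conditions: Cu(MeCN)4PF6 (5 mol %), 2,2'-(propane-2,2-diyl)bis(4-phenyl-4,5-dihydrooxazole) (6 mol %, the enantiomer chosen for the 8aR product), NaB[3,5-(CF3)2C6H3]4 (6 mol %), CH2Cl2, 40 °C, slow addition of 5
Reagents that add atoms: none
Why: Loss of N2 from 5 at monovalent copper should give an electrophilic keto-carbene that cyclopropanates the ipso–ortho bond of the anisole ring to norcaradiene 6, whose disrotatory six-electron electrocyclic opening gives cycloheptatriene 7; this is the intramolecular Buchner reaction known for 1-diazo-4-arylbutan-2-ones, α-methyl cases included. The cyclopentanone closes by the C8a–C3a bond, a five-membered closure of the carbene onto the ipso carbon through the CH2–CH2–C(=O) tether. The seven-membered ring arises by expansion of the benzene ring, C8a–C8 forming in the cyclopropanation and the C3a–C8 bond then breaking. C8a, the only new stereocentre, is set by the C2-symmetric bis(oxazoline) ligand on copper, which selects one of the two enantiotopic ipso–ortho bonds. Arene addition must win over 1,2-hydride shift from the methyl group and over C–H insertion; the short tether holding the carbene over the electron-rich ring secures this, and the para position of the methoxy group makes both ortho carbons equivalent so that one constitutional isomer can form.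

Step 4
Reactants: 7 (8aR)-6-methoxy-8a-methyl-3,8a-dihydroazulen-1(2H)-one
Product: 8 (1R,8aR)-6-methoxy-8a-methyl-1,2,3,8a-tetrahydroazulen-1-ol
Conditions: NaBH4, MeOH, 0 °C; aq NaHCO3 work-up
Reagents that add atoms: none
Why: Borohydride reduction of the cyclopentanone should proceed by hydride attack anti to the angular methyl (as with 17-keto steroids and 7a-methylhydrindan-1-ones bearing the same exocyclic C3a=C4 unsaturation), placing the hydroxyl α, cis to the methyl, while the trienol ether survives the basic medium.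

Step 5
Reactants: 8 (1R,8aR)-6-methoxy-8a-methyl-1,2,3,8a-tetrahydroazulen-1-ol
Product: 9 6,6-ethylenedioxy-8aα-methyl-1,2,3,5,6,8a-hexahydroazulen-1α-ol
Conditions: HOCH2CH2OH (10 equiv), pyridinium p-toluenesulfonate (5 mol %), benzene, 4 Å molecular sieves, rt
Reagents that add atoms: ethane-1,2-diol, OCCO
Why: Acid-catalysed transketalisation of the dienol ether (C-protonation, capture of the oxocarbenium ion by the diol, loss of methanol) should give the dioxolane with the unconjugated trisubstituted C3a=C4 alkene, the position ketals of this type adopt as in the ketalisation of steroidal 3-alkoxy-3,5-dienes, which frees that alkene for epoxidation.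

Step 6
Reactants: 9 6,6-ethylenedioxy-8aα-methyl-1,2,3,5,6,8a-hexahydroazulen-1α-ol
Product: 10 3aα,4α-epoxy-6,6-ethylenedioxy-8aα-methyl-1,2,3,3a,4,5,6,8a-octahydroazulen-1α-ol
Conditions: VO(acac)2 (5 mol %), t-BuOOH (1.5 equiv, in decane), CH2Cl2, 0 °C → rt
Reagents that add atoms: tert-butyl hydroperoxide, CC(C)(C)OO
Why: In this hydroxyl-directed vanadium-catalysed epoxidation of a homoallylic alcohol the vanadate ester of the 1α-hydroxyl should deliver oxygen to the α face of the electron-rich trisubstituted C3a=C4 bond rather than to the disubstituted, ketal-deactivated C7=C8 bond, fixing the C3a–O bond cis to the angular methyl.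

Step 7
Reactants: 10 3aα,4α-epoxy-6,6-ethylenedioxy-8aα-methyl-1,2,3,3a,4,5,6,8a-octahydroazulen-1α-ol
Product: 12 1α,3aα-dihydroxy-8aα-methyl-2,3,3a,4,5,8a-hexahydroazulen-6(1H)-one, via hydroxy ketal 11 (not isolated)
Conditions: LiAlH4 (3 equiv), THF, 0 °C → 60 °C; then 1 M aq HCl, THF, rt
Reagents that add atoms: water, O
Why: Hydride should open the trisubstituted epoxide by SN2 attack at the secondary carbon C4 (as in the reduction of steroidal 5,6-epoxides to 5-ols), leaving the tertiary 3aα-alcohol with its C–O bond intact, and the acidic work-up then hydrolyses the allylic dioxolane to the C7=C8 enone.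

Step 8
Reactants: 12 1α,3aα-dihydroxy-8aα-methyl-2,3,3a,4,5,8a-hexahydroazulen-6(1H)-one
Product: 13 6,8aα-dimethyl-1,2,3,3a,4,5,6,8a-octahydroazulene-1α,3aα,6-triol
Conditions: MeLi (4 equiv), CeCl3 (4.5 equiv, dried), THF, −78 °C; aq NH4Cl
Reagents that add atoms: methyllithium, [Li]C
Why: Organocerium 1,2-addition to the enone carbonyl should occur without enolisation or conjugate addition, and the configuration created at C6 is immaterial because that carbon becomes trigonal again in step 10.

Step 9
Reactants: 13 6,8aα-dimethyl-1,2,3,3a,4,5,6,8a-octahydroazulene-1α,3aα,6-triol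
Product: 14 1α-(tert-butyldimethylsilyloxy)-6,8aα-dimethyl-1,2,3,3a,4,5,6,8a-octahydroazulene-3aα,6-diol
Conditions: TBSCl (1.5 equiv), imidazole (3 equiv), DMF, rt
Reagents that add atoms: tert-butyldimethylsilyl chloride, CC(C)(C)[Si](C)(C)Cl
Why: Silyl ether formation with TBSCl and imidazole distinguishes the secondary C1 hydroxyl from the two tertiary alcohols, keeping C1 at the alcohol level through the chromium oxidation so that no C1 ketone can compete in the later directed reduction.

Step 10
Reactants: 14 1α-(tert-butyldimethylsilyloxy)-6,8aα-dimethyl-1,2,3,3a,4,5,6,8a-octahydroazulene-3aα,6-diol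
Product: 15 1α-(tert-butyldimethylsilyloxy)-3aα-hydroxy-6,8aα-dimethyl-1,2,3,3a,4,5-hexahydroazulen-8(8aH)-one
Conditions: pyridinium chlorochromate (3 equiv), 4 Å molecular sieves, CH2Cl2, rt
Reagents that add atoms: pyridinium chlorochromate, [O-][Cr](=O)(=O)Cl.c1cc[nH+]cc1
Why: In the Babler–Dauben oxidative transposition the chromate ester of the tertiary allylic alcohol should shift to C8 and be oxidised there, giving the β-methyl enone with oxygen moved from C6 to C8, while the non-allylic tertiary 3a-hydroxyl cannot be oxidised.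

Step 11
Reactants: 15 1α-(tert-butyldimethylsilyloxy)-3aα-hydroxy-6,8aα-dimethyl-1,2,3,3a,4,5-hexahydroazulen-8(8aH)-one
Product: 16 1α-(tert-butyldimethylsilyloxy)-6,8aα-dimethyl-1,2,3,3a,4,5,8,8a-octahydroazulene-3aα,8β-diol
Conditions: Me4NBH(OAc)3 (5 equiv), MeCN/AcOH 1:1, −30 °C → −20 °C
Reagents that add atoms: none
Why: In the Evans–Saksena reduction the 3aα-hydroxyl should exchange onto boron and deliver hydride within the molecule to the α face of the C8 carbonyl, giving the 1,3-anti diol, that is the 8β-alcohol trans to the angular methyl, by 1,2-reduction only.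

Step 12
Reactants: 16 1α-(tert-butyldimethylsilyloxy)-6,8aα-dimethyl-1,2,3,3a,4,5,8,8a-octahydroazulene-3aα,8β-diol; 17 4-methoxybenzoyl chloride
Product: 18 1α-(tert-butyldimethylsilyloxy)-3aα-hydroxy-6,8aα-dimethyl-1,2,3,3a,4,5,8,8a-octahydroazulen-8β-yl 4-methoxybenzoate
Conditions: 17 (1.5 equiv), Et3N (3 equiv), DMAP (0.2 equiv), CH2Cl2, 0 °C → rt
Reagents that add atoms: none
Why: DMAP-catalysed acyl transfer should esterify the secondary allylic C8 hydroxyl while the tertiary 3a-hydroxyl does not react.

Step 13
Reactants: 18 1α-(tert-butyldimethylsilyloxy)-3aα-hydroxy-6,8aα-dimethyl-1,2,3,3a,4,5,8,8a-octahydroazulen-8β-yl 4-methoxybenzoate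
Product: 19 1α,3aα-dihydroxy-6,8aα-dimethyl-1,2,3,3a,4,5,8,8a-octahydroazulen-8β-yl 4-methoxybenzoate
Conditions: HF·pyridine, pyridine, THF, 0 °C → rt
Reagents that add atoms: none
Why: Fluoride-mediated silyl ether cleavage under pyridine buffering should free the C1 hydroxyl without touching the allylic ester or the tertiary alcohol.

Step 14
Reactants: 19 1α,3aα-dihydroxy-6,8aα-dimethyl-1,2,3,3a,4,5,8,8a-octahydroazulen-8β-yl 4-methoxybenzoate
Product: 21 3aα-hydroxy-6,8aα-dimethyl-1-oxo-1,3a,4,5,8,8a-hexahydroazulen-8β-yl 4-methoxybenzoate, via saturated ketone 20 (not isolated)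
Conditions: IBX (3.5 equiv), DMSO/fluorobenzene 1:2, 70 °C
Reagents that add atoms: none
Why: IBX should oxidise the secondary alcohol to the ketone and, at this temperature, dehydrogenate it through its enol (IBX ketone dehydrogenation), and because C8a is quaternary the ketone can enolise only toward C2, so the C2=C3 enone is the single regioisomer.

Step 15
Reactants: 21 3aα-hydroxy-6,8aα-dimethyl-1-oxo-1,3a,4,5,8,8a-hexahydroazulen-8β-yl 4-methoxybenzoate
Product: 22 (3R,3aS,8R,8aR)-3a-hydroxy-6,8a-dimethyl-1-oxo-3-(propan-2-yl)-1,2,3,3a,4,5,8,8a-octahydroazulen-8-yl 4-methoxybenzoate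
Conditions: i-PrMgCl (2.5 equiv), CuBr·SMe2 (20 mol %), THF, −78 °C → −40 °C; aq NH4Cl
Reagents that add atoms: isopropylmagnesium chloride, CC(C)[Mg]Cl
Why: In this conjugate addition of a Grignard reagent catalysed by monovalent copper the isopropyl group should reach C3 from the convex α face, beside the small magnesium alkoxide of the 3a-hydroxyl (which can guide the reagent) and away from the C4 methylene of the seven-membered ring, setting isopropyl cis to the hydroxyl, while the trisubstituted C6=C7 alkene and the hindered aryl ester stay inert at low temperature.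

**Compound list**

1 | 3-(4-methoxyphenyl)propanoic acid | COc1ccc(CCC(O)=O)cc1 | starting material
2 | 3-(4-methoxyphenyl)propanoyl chloride | COc1ccc(CCC(Cl)=O)cc1 | intermediate
3 | N-ethyl-N-nitrosourea | CCN(N=O)C(N)=O | starting material
4 | diazoethane | CC=[N+]=[N-] | intermediate (not isolated)
5 | 2-diazo-5-(4-methoxyphenyl)pentan-3-one | COc1ccc(CCC(=O)C(C)=[N+]=[N-])cc1 | intermediate
6 | norcaradiene valence isomer of 7 (cyclopropane C3a–C8–C8a, diene C4=C5/C6=C7, 6-methoxy, 8a-methyl, 1-ketone) | COC1=C[C@@H]2[C@@]3(C)C(=O)CC[C@@]23C=C1 | intermediate (not isolated)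
7 | (8aR)-6-methoxy-8a-methyl-3,8a-dihydroazulen-1(2H)-one | COC1=CC=C2CCC(=O)[C@]2(C)C=C1 | intermediate
8 | (1R,8aR)-6-methoxy-8a-methyl-1,2,3,8a-tetrahydroazulen-1-ol (1-OH cis to 8a-methyl) | COC1=CC=C2CC[C@@H](O)[C@]2(C)C=C1 | intermediate
9 | 6,6-ethylenedioxy-8aα-methyl-1,2,3,5,6,8a-hexahydroazulen-1α-ol (alkenes C3a=C4 and C7=C8) | O[C@@H]1CCC2=CCC3(OCCO3)C=C[C@@]12C | intermediate
10 | 3aα,4α-epoxy-6,6-ethylenedioxy-8aα-methyl-1,2,3,3a,4,5,6,8a-octahydroazulen-1α-ol | O[C@@H]1CC[C@@]23O[C@@H]2CC4(OCCO4)C=C[C@@]13C | intermediate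
11 | 6,6-ethylenedioxy-8aα-methyl-1,2,3,3a,4,5,6,8a-octahydroazulene-1α,3aα-diol | O[C@@H]1CC[C@@]2(O)CCC3(OCCO3)C=C[C@@]12C | intermediate (not isolated)
12 | 1α,3aα-dihydroxy-8aα-methyl-2,3,3a,4,5,8a-hexahydroazulen-6(1H)-one | O[C@@H]1CC[C@@]2(O)CCC(=O)C=C[C@@]12C | intermediate
13 | 6,8aα-dimethyl-1,2,3,3a,4,5,6,8a-octahydroazulene-1α,3aα,6-triol (either C6 epimer) | O[C@@H]1CC[C@@]2(O)CCC(C)(O)C=C[C@@]12C | intermediate
14 | 1α-(tert-butyldimethylsilyloxy)-6,8aα-dimethyl-1,2,3,3a,4,5,6,8a-octahydroazulene-3aα,6-diol | CC(C)(C)[Si](C)(C)O[C@@H]1CC[C@@]2(O)CCC(C)(O)C=C[C@@]12C | intermediate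
15 | 1α-(tert-butyldimethylsilyloxy)-3aα-hydroxy-6,8aα-dimethyl-1,2,3,3a,4,5-hexahydroazulen-8(8aH)-one | CC(C)(C)[Si](C)(C)O[C@@H]1CC[C@@]2(O)CCC(C)=CC(=O)[C@@]12C | intermediate
16 | 1α-(tert-butyldimethylsilyloxy)-6,8aα-dimethyl-1,2,3,3a,4,5,8,8a-octahydroazulene-3aα,8β-diol | CC(C)(C)[Si](C)(C)O[C@@H]1CC[C@@]2(O)CCC(C)=C[C@@H](O)[C@@]12C | intermediate
17 | 4-methoxybenzoyl chloride | COc1ccc(cc1)C(Cl)=O | starting material
18 | 1α-(tert-butyldimethylsilyloxy)-3aα-hydroxy-6,8aα-dimethyl-1,2,3,3a,4,5,8,8a-octahydroazulen-8β-yl 4-methoxybenzoate | CC(C)(C)[Si](C)(C)O[C@@H]1CC[C@@]2(O)CCC(C)=C[C@@H](OC(=O)c3ccc(OC)cc3)[C@@]12C | intermediate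
19 | 1α,3aα-dihydroxy-6,8aα-dimethyl-1,2,3,3a,4,5,8,8a-octahydroazulen-8β-yl 4-methoxybenzoate | O[C@@H]1CC[C@@]2(O)CCC(C)=C[C@@H](OC(=O)c3ccc(OC)cc3)[C@@]12C | intermediate
20 | 3aα-hydroxy-6,8aα-dimethyl-1-oxo-1,2,3,3a,4,5,8,8a-octahydroazulen-8β-yl 4-methoxybenzoate | O=C1CC[C@@]2(O)CCC(C)=C[C@@H](OC(=O)c3ccc(OC)cc3)[C@@]12C | intermediate (not isolated)
21 | 3aα-hydroxy-6,8aα-dimethyl-1-oxo-1,3a,4,5,8,8a-hexahydroazulen-8β-yl 4-methoxybenzoate | O=C1C=C[C@@]2(O)CCC(C)=C[C@@H](OC(=O)c3ccc(OC)cc3)[C@@]12C | intermediate
22 | (3R,3aS,8R,8aR)-3a-hydroxy-6,8a-dimethyl-1-oxo-3-(propan-2-yl)-1,2,3,3a,4,5,8,8a-octahydroazulen-8-yl 4-methoxybenzoate (3α-isopropyl, 3aα-OH, 8β-ester, 8aα-methyl) | COc1ccc(C(=O)O[C@@H]2C=C(C)CC[C@]3(O)[C@@H](C(C)C)CC(=O)[C@]23C)cc1 | target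

**Count and risks**

Total steps: 15. Longest linear sequence: 15 steps (from 1).

Steps most likely to fail:

Step 15. The isopropyl group may be delivered to the β face of C3 or without facial preference. Fallback, from 21 back to 22: the conjugate adduct, then largely the 3β-isopropyl ketone F1, would not be separated from its epimer but dehydrogenated with IBX (DMSO, 75 °C) to the 3-isopropyl cyclopentenone F2, in which C3 is trigonal again. Conjugate reduction with [(Ph3P)CuH]6 (toluene, rt) then brings hydride instead of carbon to C3, so the facial preference that misplaced the isopropyl group now places hydrogen on the β face and leaves isopropyl α, giving 22.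

Step 3. The copper carbene may discriminate poorly between the two enantiotopic ipso–ortho bonds, or be lost to 1,2-hydride shift. Fallback, from 5 back to 8: cyclisation with achiral Rh2(OAc)4 (CH2Cl2, 40 °C), the long-established catalyst for this ring expansion, would give the racemic azulenone F3. Kinetic resolution by Corey–Bakshi–Shibata reduction ((S)-2-methyl-CBS-oxazaborolidine 10 mol %, BH3·SMe2 0.5 equiv, THF, −20 °C) should then reduce the 8aR enantiomer faster, because for it the reagent's preference for the 1R carbinol and the substrate's preference for hydride attack anti to the methyl coincide. Chromatography separates alcohol 8 from unreduced 8aS ketone.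

Step 11. Ligand exchange at the hindered tertiary hydroxyl may be too slow to guide the hydride, so that reduction stalls or gives the 8α-alcohol. Fallback, from 15 back to 18: Luche reduction (NaBH4, CeCl3·7H2O, MeOH, −78 °C) is expected to attack anti to the angular methyl and give the 8α-alcohol F4. Mitsunobu esterification with 4-methoxybenzoic acid (PPh3, diisopropyl azodicarboxylate, toluene, 0 °C → rt) then inverts C8 and installs the ester in one operation, giving 18.

Further compounds
F1 | step 15 | 3aα-hydroxy-6,8aα-dimethyl-1-oxo-3β-(propan-2-yl)-1,2,3,3a,4,5,8,8a-octahydroazulen-8β-yl 4-methoxybenzoate (3-epimer of 22) | O=C1C[C@@H](C(C)C)[C@@]2(O)CCC(C)=C[C@@H](OC(=O)c3ccc(OC)cc3)[C@@]12C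
F2 | step 15 | 3aα-hydroxy-6,8aα-dimethyl-1-oxo-3-(propan-2-yl)-1,3a,4,5,8,8a-hexahydroazulen-8β-yl 4-methoxybenzoate | O=C1C=C(C(C)C)[C@@]2(O)CCC(C)=C[C@@H](OC(=O)c3ccc(OC)cc3)[C@@]12C
F3 | step 3 | racemic 6-methoxy-8a-methyl-3,8a-dihydroazulen-1(2H)-one | COC1=CC=C2CCC(=O)C2(C)C=C1
F4 | step 11 | 1α-(tert-butyldimethylsilyloxy)-6,8aα-dimethyl-1,2,3,3a,4,5,8,8a-octahydroazulene-3aα,8α-diol | CC(C)(C)[Si](C)(C)O[C@@H]1CC[C@@]2(O)CCC(C)=C[C@H](O)[C@@]12C
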